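Each half of the target is a cyclohepta[b]pyran in which C7 (C=O) and C9a (bearing O1) are spanned by C8–C9 just as the carbonyl carbons of cyclopentane-1,3-dione are spanned by its CH2CH2 unit, while C4a and C5 (with its methyl) map onto the triple bond of a but-2-ynyl group on C4. The precursor is therefore the dione enol ether of a chiral 1-silyloxyhept-5-yn-2-ol. Irradiation welds alkyne to enone (C4a–C9a, C5–C6) and scission of the former enone bond C6–C9a then delivers dihydropyran ring and seven-membered dienone in one operation. Both halves diverge from one Sharpless epoxide, are united by Suzuki coupling and are raised to tropolones together at the end.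

Key step: step 7

Remark on the chemistry: the two tropolone tautomers (7-oxo-8-hydroxy and 8-oxo-7-hydroxy) interconvert rapidly, so 27 is written as the tautomer of the target SMILES; cyclohepta[b]pyran locants are used throughout, and primed locants denote the half without the C3 methyl group.

Step 1
Reactants: 1 prop-2-yn-1-ol; 2 1-bromobut-2-yne
Product: 3 hepta-2,5-diyn-1-ol
Conditions: CuI (20 mol %), Bu4NBr (20 mol %), K2CO3, DMF, rt
Reagents that add atoms: none
Why: Copper-catalysed sp–sp3 coupling of a terminal alkyne with a propargylic bromide (via the copper acetylide) is the standard entry to skipped diynes, tolerates the free hydroxyl group and creates no stereocentre.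

Step 2
Reactants: 3 hepta-2,5-diyn-1-ol
Product: 4 (E)-hept-2-en-5-yn-1-ol
Conditions: NaAlH2(OCH2CH2OMe)2 (1.5 equiv), THF, 0 °C → rt; aq potassium sodium tartrate
Reagents that add atoms: none
Why: Hydroxyl-directed trans-hydroalumination of a propargylic alcohol: hydride is delivered within the alkoxyaluminate only to the neighbouring triple bond, so protonolysis should give the E-allylic alcohol while the remote but-2-ynyl triple bond is left alone.

Step 3
Reactants: 4 (E)-hept-2-en-5-yn-1-ol
Product: 5 [(2S,3S)-3-(but-2-yn-1-yl)oxiran-2-yl]methanol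
Conditions: Ti(OiPr)4 (10 mol %), L-(+)-diethyl tartrate (12 mol %), t-BuOOH, 4 Å MS, CH2Cl2, −20 °C
Reagents that add atoms: tert-butyl hydroperoxide, CC(C)(C)OO
Why: Sharpless asymmetric epoxidation, in which the titanium–L-(+)-tartrate complex delivers oxygen to one face of the E-allylic alcohol to give the (2S,3S)-epoxide; this sets the C2–O configuration of both halves, and the alkyne is inert to t-BuOOH.

Step 4
Reactants: 5 [(2S,3S)-3-(but-2-yn-1-yl)oxiran-2-yl]methanol
Product: 6 (2R,3R)-3-methylhept-5-yne-1,2-diol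
Conditions: Me3Al (3 equiv), CH2Cl2–hexane, −20 → 0 °C; aq potassium sodium tartrate
Reagents that add atoms: trimethylaluminium, C[Al](C)C
Why: Organoaluminium opening of a 2,3-epoxy alcohol: the aluminium alkoxide activates the oxirane and methyl is transferred to C3 in an SN2 manner with inversion, which sets C3 as R, leaves C2 untouched (now R by a change of priorities only) and gives the 1,2-diol whose anti pattern becomes the 2,3-trans relationship of the pyran ring.

Step 5
Reactants: 6 (2R,3R)-3-methylhept-5-yne-1,2-diol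
Product: 7 (2R,3R)-1-(tert-butyldiphenylsilyloxy)-3-methylhept-5-yn-2-ol
Conditions: t-BuPh2SiCl (1.05 equiv), imidazole, CH2Cl2, 0 °C
Reagents that add atoms: tert-butyl(chloro)diphenylsilane, CC(C)(C)[Si](Cl)(c1ccccc1)c1ccccc1
Why: Selective silylation of the primary hydroxyl group by a bulky chlorosilane; tert-butyldiphenylsilyl is preferred to smaller silyl groups because it has to outlast hot sulfonic acid in step 6 and BF3 in step 7 and is transparent at 300 nm.

Step 6
Reactants: 7 (2R,3R)-1-(tert-butyldiphenylsilyloxy)-3-methylhept-5-yn-2-ol; 8 cyclopentane-1,3-dione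
Product: 9 3-{[(2R,3R)-1-(tert-butyldiphenylsilyloxy)-3-methylhept-5-yn-2-yl]oxy}cyclopent-2-en-1-one
Conditions: 8 (2 equiv), p-TsOH·H2O (5 mol %), toluene, Dean–Stark, reflux
Reagents that add atoms: none
Why: Acid-catalysed enol etherification of a cyclic 1,3-dione (a vinylogous Fischer esterification) driven by azeotropic removal of water; the alcohol oxygen is the nucleophile, so the C2–O bond is never broken and C2 is retained, and the acidic medium excludes the 1,2-silyl shift that an alkoxide would invite.

Step 7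
Reactants: 9 3-{[(2R,3R)-1-(tert-butyldiphenylsilyloxy)-3-methylhept-5-yn-2-yl]oxy}cyclopent-2-en-1-one
Product: 11 (2R,3R)-2-[(tert-butyldiphenylsilyloxy)methyl]-3,5-dimethyl-3,4,8,9-tetrahydrocyclohepta[b]pyran-7(2H)-one, via cyclobutene photoadduct 10 (not isolated)
Conditions: hν (300 nm, Pyrex), Ar-sparged CH2Cl2 (5 mM), rt; lamp off, concentrate to 0.05 M; BF3·OEt2 (0.3 equiv), −78 → 0 °C; aq NaHCO3
Reagents that add atoms: none
Why: Excitation at 300 nm and intersystem crossing give the triplet vinylogous ester, whose β-carbon C9a adds to the near alkyne carbon C4a in a 6-exo-dig sense (this closes the dihydropyran ring), and after spin inversion the vinyl/α-keto 1,4-biradical couples C5 to C6 to close the cyclobutene of 10. The closest known reaction type is the intramolecular enone–alkyne [2+2] photocycloaddition of 3-alkoxyenones combined with the de Mayo-type fragmentation of donor–acceptor four-membered rings. BF3 bound to the C7 carbonyl then induces heterolysis of the ring-fusion bond C6–C9a, pushed by the O1 lone pair and pulled by the boron enolate, so the seven-membered ring arises by two-carbon enlargement of the cyclopentenone and not by an end-to-end closure; because the cleavage is stepwise it escapes the conrotatory course that would force a trans double bond into the ring. C6 and C9a of 10 are necessarily cis-fused, both return to sp2 in 11, and no lasting stereocentre is created, while C2 and C3 are spectators. Regioselectivity (straight, not crossed) is secured by the four-atom tether O1–C2–C3–C4, since the crossed mode would need a bridgehead cyclobutene, and bond selectivity in the opening is secured because only C6–C9a carries both the donor and the acceptor. Cutting the light before the acid is added keeps the strongly absorbing dienone 11 out of the photoreactor, and the 300 nm window limits a secondary 1,3-acyl shift of the β,γ-unsaturated ketone 10.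

Step 8
Reactants: 11 (2R,3R)-2-[(tert-butyldiphenylsilyloxy)methyl]-3,5-dimethyl-3,4,8,9-tetrahydrocyclohepta[b]pyran-7(2H)-one
Product: 12 (2R,3R)-2-(hydroxymethyl)-3,5-dimethyl-3,4,8,9-tetrahydrocyclohepta[b]pyran-7(2H)-one
Conditions: Bu4NF, AcOH (1:1), THF, 0 °C → rt
Reagents that add atoms: none
Why: Fluoride-mediated cleavage of the silyl ether, with acetic acid tempering the basicity of fluoride so that the enolisable dienone and C2 are not disturbed.

Step 9
Reactants: 12 (2R,3R)-2-(hydroxymethyl)-3,5-dimethyl-3,4,8,9-tetrahydrocyclohepta[b]pyran-7(2H)-one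
Product: 13 (2R,3R)-3,5-dimethyl-7-oxo-2,3,4,7,8,9-hexahydrocyclohepta[b]pyran-2-carbaldehyde
Conditions: Dess–Martin periodinane, CH2Cl2, 0 °C → rt
Reagents that add atoms: none
Why: Dess–Martin oxidation stops at the aldehyde under base-free conditions, so the α-oxygenated stereocentre C2 (already the more stable 2,3-trans isomer) should not epimerise, and the aldehyde is used without storage.

Step 10
Reactants: 13 (2R,3R)-3,5-dimethyl-7-oxo-2,3,4,7,8,9-hexahydrocyclohepta[b]pyran-2-carbaldehyde
Product: 14 (2R,3R)-2-[(E)-2-iodoethenyl]-3,5-dimethyl-3,4,8,9-tetrahydrocyclohepta[b]pyran-7(2H)-one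
Conditions: CrCl2 (6 equiv), CHI3 (2 equiv), THF–dioxane, 0 °C
Reagents that add atoms: iodoform, IC(I)I
Why: Takai olefination: the geminal dichromium species from CHI3 adds to the aldehyde far faster than to the vinylogous-ester ketone and eliminates to the E-iodoalkene under non-basic conditions that spare C2.

Step 11
Reactants: 5 [(2S,3S)-3-(but-2-yn-1-yl)oxiran-2-yl]methanol
Product: 15 (2R)-hept-5-yne-1,2-diol
Conditions: Ti(OiPr)4 (1.5 equiv), LiBH4 (2 equiv), benzene, rt; dilute aq acid work-up
Reagents that add atoms: none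
Why: Titanium-assisted borohydride opening of a 2,3-epoxy alcohol: coordination of the alkoxide and the oxirane oxygen to titanium directs hydride to C3′, giving the 1,2-diol with C2′ untouched, and LiBH4 does not reduce the alkyne.

Step 12
Reactants: 15 (2R)-hept-5-yne-1,2-diol
Product: 16 (2R)-1-(tert-butyldiphenylsilyloxy)hept-5-yn-2-ol
Conditions: t-BuPh2SiCl (1.05 equiv), imidazole, CH2Cl2, 0 °C
Reagents that add atoms: tert-butyl(chloro)diphenylsilane, CC(C)(C)[Si](Cl)(c1ccccc1)c1ccccc1
Why: Selective silylation of the primary hydroxyl group by a bulky chlorosilane, for the reasons given in step 5.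

Step 13
Reactants: 16 (2R)-1-(tert-butyldiphenylsilyloxy)hept-5-yn-2-ol; 8 cyclopentane-1,3-dione
Product: 17 3-{[(2R)-1-(tert-butyldiphenylsilyloxy)hept-5-yn-2-yl]oxy}cyclopent-2-en-1-one
Conditions: 8 (2 equiv), p-TsOH·H2O (5 mol %), toluene, Dean–Stark, reflux
Reagents that add atoms: none
Why: Acid-catalysed enol etherification as in step 6, again with retention at C2′ because only the O–H bond of the alcohol is broken.

Step 14
Reactants: 17 3-{[(2R)-1-(tert-butyldiphenylsilyloxy)hept-5-yn-2-yl]oxy}cyclopent-2-en-1-one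
Product: 19 (2R)-2-[(tert-butyldiphenylsilyloxy)methyl]-5-methyl-3,4,8,9-tetrahydrocyclohepta[b]pyran-7(2H)-one, via cyclobutene photoadduct 18 (not isolated)
Conditions: hν (300 nm, Pyrex), Ar-sparged CH2Cl2 (5 mM), rt; lamp off, concentrate to 0.05 M; BF3·OEt2 (0.3 equiv), −78 → 0 °C; aq NaHCO3
Reagents that add atoms: none
Why: The same intramolecular enone–alkyne [2+2] photocycloaddition and push–pull cyclobutene fragmentation as in step 7, in which the four-atom tether again enforces C4a′–C9a′ and C5′–C6′ bonding, the two ring-fusion centres are transient and C2′ is a spectator.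

Step 15
Reactants: 19 (2R)-2-[(tert-butyldiphenylsilyloxy)methyl]-5-methyl-3,4,8,9-tetrahydrocyclohepta[b]pyran-7(2H)-one
Product: 20 (2R)-2-(hydroxymethyl)-5-methyl-3,4,8,9-tetrahydrocyclohepta[b]pyran-7(2H)-one
Conditions: Bu4NF, AcOH (1:1), THF, 0 °C → rt
Reagents that add atoms: none
Why: Buffered fluoride desilylation as in step 8, mild enough for the enolisable dienone.

Step 16
Reactants: 20 (2R)-2-(hydroxymethyl)-5-methyl-3,4,8,9-tetrahydrocyclohepta[b]pyran-7(2H)-one
Product: 21 (2R)-5-methyl-7-oxo-2,3,4,7,8,9-hexahydrocyclohepta[b]pyran-2-carbaldehyde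
Conditions: Dess–Martin periodinane, CH2Cl2, 0 °C → rt
Reagents that add atoms: none
Why: Dess–Martin oxidation under base-free conditions; C2′ is the only stereocentre here, so the aldehyde is taken on at once to avoid racemisation by enolisation.

Step 17
Reactants: 21 (2R)-5-methyl-7-oxo-2,3,4,7,8,9-hexahydrocyclohepta[b]pyran-2-carbaldehyde
Product: 22 (2R)-5-methyl-2-[(E)-2-(4,4,5,5-tetramethyl-1,3,2-dioxaborolan-2-yl)ethenyl]-3,4,8,9-tetrahydrocyclohepta[b]pyran-7(2H)-one
Conditions: Cl2CHB(pin) (2 equiv), CrCl2 (8 equiv), LiI (4 equiv), THF, rt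
Reagents that add atoms: 2-(dichloromethyl)-4,4,5,5-tetramethyl-1,3,2-dioxaborolane, ClC(Cl)B1OC(C)(C)C(C)(C)O1
Why: Takai–Utimoto olefination (the boron variant of the chromium olefination): the geminal dichromium boronate adds chemoselectively to the aldehyde and eliminates to the E-alkenylboronate without any base that could touch C2′.

Step 18
Reactants: 14 (2R,3R)-2-[(E)-2-iodoethenyl]-3,5-dimethyl-3,4,8,9-tetrahydrocyclohepta[b]pyran-7(2H)-one; 22 (2R)-5-methyl-2-[(E)-2-(4,4,5,5-tetramethyl-1,3,2-dioxaborolan-2-yl)ethenyl]-3,4,8,9-tetrahydrocyclohepta[b]pyran-7(2H)-one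
Product: 23 (2R,3R)-3,5-dimethyl-2-{(1E,3E)-4-[(2R)-5-methyl-7-oxo-2,3,4,7,8,9-hexahydrocyclohepta[b]pyran-2-yl]buta-1,3-dien-1-yl}-3,4,8,9-tetrahydrocyclohepta[b]pyran-7(2H)-one
Conditions: PdCl2(dppf) (5 mol %), K3PO4 (aq), degassed THF, rt
Reagents that add atoms: none
Why: Suzuki–Miyaura alkenyl–alkenyl coupling, which retains both E geometries and so gives the E,E-diene; room temperature and the fast oxidative addition into the C–I bond are chosen to outrun ionisation of the allylic C2–O1 bonds by zerovalent palladium, and a cross-coupling is preferred to any sulfone or phosphorus carbanion beside C2 or C2′, which would expel O1 as a doubly vinylogous carboxylate.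

Step 19
Reactants: 23 (2R,3R)-3,5-dimethyl-2-{(1E,3E)-4-[(2R)-5-methyl-7-oxo-2,3,4,7,8,9-hexahydrocyclohepta[b]pyran-2-yl]buta-1,3-dien-1-yl}-3,4,8,9-tetrahydrocyclohepta[b]pyran-7(2H)-one
Product: 25 8,8′-dihydroxy derivative of 23 (bis-acyloin; epimers at C8 and C8′), via disodium C7–C8 bis-enolate 24 (not isolated)
Conditions: NaN(SiMe3)2 (2.4 equiv), THF, −78 °C; 3-phenyl-2-(phenylsulfonyl)oxaziridine (3 equiv), −78 °C; AcOH quench
Reagents that add atoms: 3-phenyl-2-(phenylsulfonyl)-1,2-oxaziridine, O=S(=O)(N1OC1c1ccccc1)c1ccccc1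
Why: Kinetic deprotonation of a conjugated ketone by a hindered amide base takes the α′ proton (C8 and C8′), and Davis oxidation of the enolates by the N-sulfonyloxaziridine transfers oxygen to these carbons without touching diene or enol ethers; the new carbinol centres form without control and are erased in step 20.

Step 20
Reactants: 25 8,8′-dihydroxy derivative of 23 (bis-acyloin)
Product: 27 (2R,3R)-8-hydroxy-2-{(1E,3E)-4-[(2R)-8-hydroxy-5-methyl-7-oxo-2,3,4,7-tetrahydrocyclohepta[b]pyran-2-yl]buta-1,3-dien-1-yl}-3,5-dimethyl-3,4-dihydrocyclohepta[b]pyran-7(2H)-one (CNP0332980.1), via bis(7,8-dione) 26 (not isolated)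
Conditions: Dess–Martin periodinane (2.5 equiv), CH2Cl2, 0 °C → rt; aq Na2S2O3, pH 5 buffer work-up
Reagents that add atoms: none
Why: Dess–Martin oxidation of each acyloin gives the 7,8-dione, which should enolise at once through C9–H because this completes the aromatic hydroxytropone, and C2, C3 and C2′ as well as the diene are not involved.

Compound list
1 | prop-2-yn-1-ol | C#CCO | starting material
2 | 1-bromobut-2-yne | CC#CCBr | starting material
3 | hepta-2,5-diyn-1-ol | CC#CCC#CCO | intermediate
4 | (E)-hept-2-en-5-yn-1-ol | CC#CC/C=C/CO | intermediate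
5 | [(2S,3S)-3-(but-2-yn-1-yl)oxiran-2-yl]methanol (trans-epoxide, common to both halves) | OC[C@@H]1O[C@H]1CC#CC | intermediate
6 | (2R,3R)-3-methylhept-5-yne-1,2-diol | CC#CC[C@@H](C)[C@H](CO)O | intermediate
7 | (2R,3R)-1-(tert-butyldiphenylsilyloxy)-3-methylhept-5-yn-2-ol | CC#CC[C@@H](C)[C@H](CO[Si](c1ccccc1)(c1ccccc1)C(C)(C)C)O | intermediate
8 | cyclopentane-1,3-dione | O=C1CCC(=O)C1 | starting material
9 | 3-{[(2R,3R)-1-(tert-butyldiphenylsilyloxy)-3-methylhept-5-yn-2-yl]oxy}cyclopent-2-en-1-one (precursor of the key step) | CC#CC[C@@H](C)[C@H](CO[Si](c1ccccc1)(c1ccccc1)C(C)(C)C)OC1=CC(=O)CC1 | intermediate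
10 | cyclobutene photoadduct: bicyclo[3.2.0]hept-6-en-2-one core (C7 ketone, cis ring-fusion carbons C6 and C9a, C4a=C5 double bond with methyl on C5) bridged from C9a to C4a by O1–C2–C3–C4; (2R,3R); C6/C9a facial sense unassigned and transient; not isolated | CC1=C2C[C@@H](C)[C@H](CO[Si](c3ccccc3)(c3ccccc3)C(C)(C)C)OC23CCC(=O)C13 | intermediate
11 | (2R,3R)-2-[(tert-butyldiphenylsilyloxy)methyl]-3,5-dimethyl-3,4,8,9-tetrahydrocyclohepta[b]pyran-7(2H)-one (product of the key step) | CC1=CC(=O)CCC2=C1C[C@@H](C)[C@H](CO[Si](c3ccccc3)(c3ccccc3)C(C)(C)C)O2 | intermediate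
12 | (2R,3R)-2-(hydroxymethyl)-3,5-dimethyl-3,4,8,9-tetrahydrocyclohepta[b]pyran-7(2H)-one | CC1=CC(=O)CCC2=C1C[C@@H](C)[C@H](CO)O2 | intermediate
13 | (2R,3R)-3,5-dimethyl-7-oxo-2,3,4,7,8,9-hexahydrocyclohepta[b]pyran-2-carbaldehyde | CC1=CC(=O)CCC2=C1C[C@@H](C)[C@H](C=O)O2 | intermediate
14 | (2R,3R)-2-[(E)-2-iodoethenyl]-3,5-dimethyl-3,4,8,9-tetrahydrocyclohepta[b]pyran-7(2H)-one | CC1=CC(=O)CCC2=C1C[C@@H](C)[C@H](/C=C/I)O2 | intermediate
15 | (2R)-hept-5-yne-1,2-diol | CC#CCC[C@H](CO)O | intermediate
16 | (2R)-1-(tert-butyldiphenylsilyloxy)hept-5-yn-2-ol | CC#CCC[C@H](CO[Si](c1ccccc1)(c1ccccc1)C(C)(C)C)O | intermediate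
17 | 3-{[(2R)-1-(tert-butyldiphenylsilyloxy)hept-5-yn-2-yl]oxy}cyclopent-2-en-1-one | CC#CCC[C@H](CO[Si](c1ccccc1)(c1ccccc1)C(C)(C)C)OC1=CC(=O)CC1 | intermediate
18 | cyclobutene photoadduct of 17 (as 10 but without the C3 methyl group; (2R); ring-fusion centres transient; not isolated) | CC1=C2CC[C@H](CO[Si](c3ccccc3)(c3ccccc3)C(C)(C)C)OC23CCC(=O)C13 | intermediate
19 | (2R)-2-[(tert-butyldiphenylsilyloxy)methyl]-5-methyl-3,4,8,9-tetrahydrocyclohepta[b]pyran-7(2H)-one | CC1=CC(=O)CCC2=C1CC[C@H](CO[Si](c3ccccc3)(c3ccccc3)C(C)(C)C)O2 | intermediate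
20 | (2R)-2-(hydroxymethyl)-5-methyl-3,4,8,9-tetrahydrocyclohepta[b]pyran-7(2H)-one | CC1=CC(=O)CCC2=C1CC[C@H](CO)O2 | intermediate
21 | (2R)-5-methyl-7-oxo-2,3,4,7,8,9-hexahydrocyclohepta[b]pyran-2-carbaldehyde | CC1=CC(=O)CCC2=C1CC[C@H](C=O)O2 | intermediate
22 | (2R)-5-methyl-2-[(E)-2-(4,4,5,5-tetramethyl-1,3,2-dioxaborolan-2-yl)ethenyl]-3,4,8,9-tetrahydrocyclohepta[b]pyran-7(2H)-one | CC1=CC(=O)CCC2=C1CC[C@H](/C=C/B3OC(C)(C)C(C)(C)O3)O2 | intermediate
23 | bis-dienone: (2R,3R)-3,5-dimethyl-2-{(1E,3E)-4-[(2R)-5-methyl-7-oxo-2,3,4,7,8,9-hexahydrocyclohepta[b]pyran-2-yl]buta-1,3-dien-1-yl}-3,4,8,9-tetrahydrocyclohepta[b]pyran-7(2H)-one | CC1=CC(=O)CCC2=C1C[C@@H](C)[C@H](/C=C/C=C/[C@H]1CCC3=C(CCC(=O)C=C3C)O1)O2 | intermediate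
24 | disodium bis-enolate of 23 (C7=C8 and C7′=C8′ enolates; not isolated) | CC1=CC([O-])=CCC2=C1C[C@@H](C)[C@H](/C=C/C=C/[C@H]1CCC3=C(CC=C([O-])C=C3C)O1)O2.[Na+].[Na+] | intermediate
25 | bis-acyloin: 8,8′-dihydroxy derivative of 23 (epimers at C8 and C8′; C2, C3, C2′ and the E,E-diene as in 23) | CC1=CC(=O)C(O)CC2=C1C[C@@H](C)[C@H](/C=C/C=C/[C@H]1CCC3=C(CC(O)C(=O)C=C3C)O1)O2 | intermediate
26 | bis(7,8-dione) from 25 (not isolated) | CC1=CC(=O)C(=O)CC2=C1C[C@@H](C)[C@H](/C=C/C=C/[C@H]1CCC3=C(CC(=O)C(=O)C=C3C)O1)O2 | intermediate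
27 | CNP0332980.1, (2R,3R,2′R)-bis-tropolone with E,E-diene | Cc1cc(=O)c(O)cc2c1C[C@@H](C)[C@H](/C=C/C=C/[C@H]1CCc3c(C)cc(=O)c(O)cc3O1)O2 | target

Total step count: 20. Longest linear sequence: 13 steps (steps 1–10, then 18–20; the branch through steps 1–3 and 11–17 is equally long).

Steps most likely to fail

1. Step 7 (step 14 shares the risk). The triplet may add only sluggishly to the unactivated alkyne through a six-membered transition state. Hydrogen abstraction from C2–H may compete. The β,γ-unsaturated ketone of the photoadduct may undergo secondary photorearrangement. The Lewis acid may trigger an acyl migration of the Cargill type instead of C6–C9a cleavage.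
The fallback sets out from 9 and comes back at 11, and replaces the alkyne by an alkene so that the classical enone–olefin/de Mayo sequence applies.
- Semihydrogenation of 9 (H2, Pd/CaCO3 poisoned with Pb(OAc)2, quinoline, EtOAc) would give the (Z)-alkenyl enol ether F1.
- Irradiation at 300 nm would give the saturated tricyclic cyclobutane F2, which has no β,γ-unsaturated ketone chromophore.
- BF3·OEt2 would cleave its donor–acceptor bond C6–C9a, and proton loss from C4a would give the 5,6-dihydro ketone F3.
- DDQ in dioxane would abstract the C5 hydride, which is allylic to the enol ether, and loss of a C6 proton would return the route to 11.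

2. Step 19. Deprotonation at C9 or at the C5 methyl group may compete and lead through extended enolates to oxygenation at the wrong carbon. One of the two ketones may react incompletely. The enolate may add to the sulfonimine that the oxidant leaves behind.
The fallback sets out from 23 and comes back at 25, and avoids strong base altogether.
- Mn(OAc)3 in refluxing benzene effects α′-acetoxylation, a reaction known for enones and for vinylogous esters, and would give the bis(8-acetoxy) diketone F4.
- Methanolysis (K2CO3, MeOH, 0 °C) would then release 25.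

3. Step 18. Zerovalent palladium may ionise an allylic C2–O1 or C2′–O1′ bond, with loss of configuration or opening of the pyran ring. Protodeboronation of the alkenylboronate may also consume one partner.
The fallback sets out from 21 (with 14 as partner) and comes back at 23, and uses no palladium.
- Chromium olefination of 21 with Bu3SnCHBr2, CrCl2 and LiI in THF–DMF would give the (E)-alkenylstannane F5.
- F5 would be joined to 14 with the monovalent copper carboxylate Cu(O2C-2-thienyl) (copper thiophene-2-carboxylate) in NMP at 0 °C → rt, a copper-mediated stannane–iodide coupling that cannot form π-allyl species.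

Further compounds
F1 | step 7 | 3-{[(2R,3R,5Z)-1-(tert-butyldiphenylsilyloxy)-3-methylhept-5-en-2-yl]oxy}cyclopent-2-en-1-one | C/C=C\C[C@@H](C)[C@H](CO[Si](c1ccccc1)(c1ccccc1)C(C)(C)C)OC1=CC(=O)CC1
F2 | step 7 | saturated tricyclic cyclobutane (4a,5-dihydro analogue of 10; new centres unassigned) | CC1C2C[C@@H](C)[C@H](CO[Si](c3ccccc3)(c3ccccc3)C(C)(C)C)OC23CCC(=O)C13
F3 | step 7 | (2R,3R)-2-[(tert-butyldiphenylsilyloxy)methyl]-3,5-dimethyl-3,4,5,6,8,9-hexahydrocyclohepta[b]pyran-7(2H)-one (C5 epimers) | CC1CC(=O)CCC2=C1C[C@@H](C)[C@H](CO[Si](c3ccccc3)(c3ccccc3)C(C)(C)C)O2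
F4 | step 19 | 8,8′-diacetoxy derivative of 23 (epimers at C8 and C8′) | CC1=CC(=O)C(OC(C)=O)CC2=C1C[C@@H](C)[C@H](/C=C/C=C/[C@H]1CCC3=C(CC(OC(C)=O)C(=O)C=C3C)O1)O2
F5 | step 18 | (2R)-5-methyl-2-[(E)-2-(tributylstannyl)ethenyl]-3,4,8,9-tetrahydrocyclohepta[b]pyran-7(2H)-one | CC1=CC(=O)CCC2=C1CC[C@H](/C=C/[Sn](CCCC)(CCCC)CCCC)O2
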